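**Plan**

Labdane numbering is used: ring A is C1–C5 and C10, ring B is C5–C10; C18 and C19 are the acetoxymethyl carbons on C4, C20 the methyl on C10, C17 the methylene on C8, and C11–C16 the chain on C9.
Enabling feature: C4 carries two oxygenated one-carbon groups and is bonded to C5, so it can be a malonate carbon, and C10 is β to a ketone at C8. The ring-fusion bond C5–C10 therefore links the β-carbons of an alkylidene malonate and an enone.
Retrosynthesis: remove the acetates and C8=C17 (giving the C4 gem-diester and C8 ketone), then cut C9–C11, then C3–C4 (ring A), then C5–C10 (ring B); the acyclic chloro enone/alkylidene malonate is cut at C4=C5 and C8–C9.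
Forward: the chain is assembled (C9=C10 by carboalumination, C8–C9 by acylation, C4=C5 by condensation). Ring B closes first by cathodic reductive coupling with the C8 enolate kept as a silyl enol ether, ring A second by malonate alkylation. Then follow the C9 chain, the C8 methylene, ester reduction and acetylation.
Stereochemistry: C5 from a chiral scandium–pybox complex bound to the malonate; C10 relative to C5 from the E-enone in a chair transition state (trans ring fusion); C9 by equilibration to the equatorial epimer next to the C8 ketone; the 12E alkene from the E-enynol.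

Key step: step 6

Remark: the sense of induction of the scandium–pybox complex cannot be predicted with confidence. Both mirror images of the ligand are commercially available; the one that gives the drawn configuration is chosen by trial.

**Route**

Step 1
Reactants: 1 methyl 4,4-dimethoxybutanoate
Product: 2 N,4,4-trimethoxy-N-methylbutanamide
Conditions: MeNH(OMe)·HCl, i-PrMgCl, THF, −20 °C to 0 °C
Reagents that add atoms: N,O-dimethylhydroxylamine hydrochloride, CNOC.Cl
Why: Aminolysis of the ester by the chloromagnesium amide of N,O-dimethylhydroxylamine is the standard way to a Weinreb amide, and the dimethyl acetal is inert to these basic conditions.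

Step 2
Reactants: 3 5-chloropent-1-yne
Product: 5 (1E)-5-chloro-1-iodo-2-methylpent-1-ene, via alkenyldimethylalane 4 (not isolated)
Conditions: AlMe3, Cp2ZrCl2 (cat), CH2Cl2, 0 °C to rt; then I2, THF, −30 °C to 0 °C
Reagents that add atoms: trimethylaluminium, C[Al](C)C; iodine, II
Why: Zirconium-catalysed Negishi carboalumination adds methyl and aluminium syn across the terminal alkyne with the metal at the terminus, and iodinolysis of the C–Al bond with retention gives the E-iodide that fixes the later enone geometry while the primary chloride is untouched.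

Step 3
Reactants: 5 (1E)-5-chloro-1-iodo-2-methylpent-1-ene; 2 N,4,4-trimethoxy-N-methylbutanamide
Product: 7 (5E)-9-chloro-1,1-dimethoxy-6-methylnon-5-en-4-one, via alkenyllithium 6 (not isolated)
Conditions: t-BuLi (2 equiv), Et2O, −78 °C; then 2, −78 °C to 0 °C; H2O quench
Reagents that add atoms: none
Why: Iodine–lithium exchange is faster than any attack on the alkyl chloride and keeps the alkene geometry (lithium is trans to the chloropropyl arm and cannot cyclise), and the Weinreb ketone synthesis stops at the chelated tetrahedral adduct so that the E-enone is released only on work-up.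

Step 4
Reactants: 7 (5E)-9-chloro-1,1-dimethoxy-6-methylnon-5-en-4-one
Product: 8 (5E)-9-chloro-6-methyl-4-oxonon-5-enal
Conditions: 1 M HCl, THF, 0 °C to rt; used at once
Reagents that add atoms: water, O
Why: Acid-catalysed hydrolysis of an acyclic dimethyl acetal is fast under conditions too mild to isomerise the β,β-disubstituted enone or to dehydrate the 1,4-keto aldehyde to a furan.

Step 5
Reactants: 8 (5E)-9-chloro-6-methyl-4-oxonon-5-enal; 9 dimethyl malonate
Product: 10 dimethyl 2-[(5E)-9-chloro-6-methyl-4-oxonon-5-en-1-ylidene]propanedioate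
Conditions: piperidine (cat), AcOH (cat), 4 Å MS, CH2Cl2, 0 °C to rt
Reagents that add atoms: none
Why: Knoevenagel condensation under buffered amine catalysis takes place at the aldehyde only, the ketone being far less electrophilic, and the mild conditions should leave the E-enone and the chloride unchanged.

Step 6
Reactants: 10 dimethyl 2-[(5E)-9-chloro-6-methyl-4-oxonon-5-en-1-ylidene]propanedioate; 11 chlorotriethylsilane
Product: 13 dimethyl 2-[(1R,2R)-2-(3-chloropropyl)-2-methyl-4-(triethylsilyloxy)cyclohex-3-en-1-yl]propanedioate, via bis-silyl ketene acetal 12 (not isolated)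
Conditions: Sc(OTf)3 (20 mol %), C2-symmetric 2,6-bis(4-isopropyl-4,5-dihydro-1,3-oxazol-2-yl)pyridine (24 mol %, whichever enantiomer leads to 13), Et3SiCl (2.5 equiv), n-Bu4NOTf, 4 Å MS, MeCN/CH2Cl2, −20 °C; divided cell, glassy-carbon cathode, Zn anode in the anode chamber, controlled potential at the wave of the scandium-bound malonate, 2 F/mol; then pH 7 buffer/MeOH, 0 °C
Reagents that add atoms: chlorotriethylsilane (compound 11), CC[Si](CC)(CC)Cl
Why: Proposed new method: chelation of the two ester carbonyls of 10 to the Sc(OTf)3–pybox complex should shift the reduction of the alkylidene malonate to a potential at which free 10, the enone and Et3SiCl are not reduced, so that only the bound substrate accepts an electron; the resulting radical anion is nucleophilic at C5 and adds to the enone β-carbon C10, the α-keto radical is reduced at once to the C8 enolate, and Et3SiCl silylates this enolate on oxygen and also the scandium-bound malonate (which releases the Lewis acid), the ketene acetal part of 12 being hydrolysed on work-up. The closest known reactions are the racemic cathodic electrohydrocyclisation of tethered Michael acceptors and radical-anion cyclisations steered by chiral Lewis acids under photoredox conditions. Ring B closes by the C5–C10 bond in a mode that is 6-exo with respect to the malonate alkene and 6-endo with respect to the enone, through a chair-like transition state. C5 is controlled by the ligand, whose isopropyl groups shield one face of the chelated C4=C5 unit, and C10 is controlled relative to C5 by the E geometry of the enone, which places the methyl group pseudo-axial and the chloropropyl arm pseudo-equatorial, trans to the pseudo-equatorial malonyl group. The step needs β,β-coupling to win over simple saturation of either alkene, pinacol-type coupling and C–Cl cleavage, and it needs the enolate to be trapped only at C8–C9; the low reduction potential of the chelated malonate, the six-membered chair, the absence of a proton donor and the divided cell (no achiral metal ions from the anode) are meant to secure this.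

Step 7
Reactants: 13 dimethyl 2-[(1R,2R)-2-(3-chloropropyl)-2-methyl-4-(triethylsilyloxy)cyclohex-3-en-1-yl]propanedioate
Product: 14 dimethyl (4aR,8aS)-4a-methyl-6-[(triethylsilyl)oxy]-3,4,4a,7,8,8a-hexahydronaphthalene-1,1(2H)-dicarboxylate
Conditions: NaH, n-Bu4NI (cat), THF, 0 °C to 60 °C
Reagents that add atoms: none
Why: Intramolecular alkylation of the sodium malonate by the primary halide (6-exo-tet, iodide catalysis) forms C3–C4 and ring A, the trans ring fusion follows from the trans relation of malonyl group and chloropropyl arm set in step 6, and the non-nucleophilic base leaves the silyl enol ether intact.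

Step 8
Reactants: 15 (2E)-3-methylpent-2-en-4-yn-1-ol
Product: 16 (2E)-3-methylpenta-2,4-dien-1-ol
Conditions: H2 (1 atm), Pd/CaCO3 poisoned with Pb(OAc)2 (Lindlar catalyst), quinoline, EtOAc, rt
Reagents that add atoms: none
Why: Lindlar semi-hydrogenation stops at the alkene for a terminal alkyne and does not touch the trisubstituted E double bond.

Step 9
Reactants: 16 (2E)-3-methylpenta-2,4-dien-1-ol
Product: 17 (3E)-5-bromo-3-methylpenta-1,3-diene
Conditions: PBr3, pyridine (cat), Et2O, −20 °C to 0 °C; used cold without storage
Reagents that add atoms: phosphorus tribromide, BrP(Br)Br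
Why: Bromination of a primary allylic alcohol with PBr3 at low temperature is an SN2 displacement that keeps the E alkene, and because both ends of this 3-methylpentadienyl unit are CH2 groups a terminal allylic shift would give the same constitution.

Step 10
Reactants: 14 dimethyl (4aR,8aS)-4a-methyl-6-[(triethylsilyl)oxy]-3,4,4a,7,8,8a-hexahydronaphthalene-1,1(2H)-dicarboxylate; 17 (3E)-5-bromo-3-methylpenta-1,3-diene
Product: 18 dimethyl (4aR,5R,8aS)-4a-methyl-5-[(2E)-3-methylpenta-2,4-dien-1-yl]-6-oxooctahydronaphthalene-1,1(2H)-dicarboxylate (chain axial at C9)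
Conditions: BnMe3NF (anhydrous), 4 Å MS, THF, −20 °C to rt
Reagents that add atoms: none
Why: Fluoride-triggered alkylation of a silyl enol ether frees the ammonium enolate at C8–C9 only, which attacks the allylic bromide through carbon (SN2), and the electrophile is expected to enter axially on the face opposite the C10 methyl group so that the chain at the new C9 centre is at first axial.

Step 11
Reactants: 18 dimethyl (4aR,5R,8aS)-4a-methyl-5-[(2E)-3-methylpenta-2,4-dien-1-yl]-6-oxooctahydronaphthalene-1,1(2H)-dicarboxylate
Product: 19 dimethyl (4aR,5S,8aS)-4a-methyl-5-[(2E)-3-methylpenta-2,4-dien-1-yl]-6-oxooctahydronaphthalene-1,1(2H)-dicarboxylate (chain equatorial at C9)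
Conditions: NaOMe (cat), MeOH, rt
Reagents that add atoms: none
Why: Base-mediated epimerisation through the C8–C9 enolate should move the chain from the axial to the equatorial position, the thermodynamically preferred arrangement next to the ketone in the trans-decalin, which sets C9 as in the target while the methyl esters are unchanged by methoxide in methanol.

Step 12
Reactants: 19 dimethyl (4aR,5S,8aS)-4a-methyl-5-[(2E)-3-methylpenta-2,4-dien-1-yl]-6-oxooctahydronaphthalene-1,1(2H)-dicarboxylate
Product: 20 dimethyl (4aS,5R,8aS)-4a-methyl-6-methylidene-5-[(2E)-3-methylpenta-2,4-dien-1-yl]octahydronaphthalene-1,1(2H)-dicarboxylate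
Conditions: Ph3PCH3Br, KOtBu, toluene, rt to 80 °C
Reagents that add atoms: methyltriphenylphosphonium bromide, C[P+](c1ccccc1)(c1ccccc1)c1ccccc1.[Br-]
Why: Wittig methylenation with the unstabilised ylide converts hindered 8-oxo decalins of this kind into the exocyclic methylene while the hindered quaternary esters are left alone, and any enolisation at C9 returns the already favoured equatorial epimer.

Step 13
Reactants: 20 dimethyl (4aS,5R,8aS)-4a-methyl-6-methylidene-5-[(2E)-3-methylpenta-2,4-dien-1-yl]octahydronaphthalene-1,1(2H)-dicarboxylate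
Product: 21 [(4aS,5R,8aS)-4a-methyl-6-methylidene-5-[(2E)-3-methylpenta-2,4-dien-1-yl]octahydronaphthalene-1,1(2H)-diyl]dimethanol
Conditions: LiAlH4, THF, 0 °C to reflux; Fieser work-up
Reagents that add atoms: none
Why: Hydride reduction with LiAlH4 takes both esters to the primary alcohols and does not reduce the isolated methylene or the unactivated conjugated diene.

Step 14
Reactants: 21 [(4aS,5R,8aS)-4a-methyl-6-methylidene-5-[(2E)-3-methylpenta-2,4-dien-1-yl]octahydronaphthalene-1,1(2H)-diyl]dimethanol
Product: 22 [(4aS,5R,8aS)-4a-methyl-6-methylidene-5-[(2E)-3-methylpenta-2,4-dien-1-yl]octahydronaphthalene-1,1(2H)-diyl]bis(methylene) diacetate, that is (5S,9R,10S,12E)-labda-8(17),12,14-triene-18,19-diyl diacetate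
Conditions: Ac2O, pyridine, DMAP (cat), CH2Cl2, rt
Reagents that add atoms: acetic anhydride, CC(=O)OC(C)=O
Why: DMAP-catalysed acylation esterifies both neopentyl primary alcohols without touching the alkenes or any stereocentre.

**Compound list**

1 | methyl 4,4-dimethoxybutanoate | COC(=O)CCC(OC)OC | starting material
2 | N,4,4-trimethoxy-N-methylbutanamide | CON(C)C(=O)CCC(OC)OC | intermediate
3 | 5-chloropent-1-yne | C#CCCCCl | starting material
4 | [(1E)-5-chloro-2-methylpent-1-en-1-yl]dimethylalumane | C[Al](C)/C=C(\C)CCCCl | intermediate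
5 | (1E)-5-chloro-1-iodo-2-methylpent-1-ene | I/C=C(\C)CCCCl | intermediate
6 | [(1E)-5-chloro-2-methylpent-1-en-1-yl]lithium | [Li]/C=C(\C)CCCCl | intermediate
7 | (5E)-9-chloro-1,1-dimethoxy-6-methylnon-5-en-4-one | COC(OC)CCC(=O)/C=C(\C)CCCCl | intermediate
8 | (5E)-9-chloro-6-methyl-4-oxonon-5-enal | O=CCCC(=O)/C=C(\C)CCCCl | intermediate
9 | dimethyl malonate | COC(=O)CC(=O)OC | starting material
10 | dimethyl 2-[(5E)-9-chloro-6-methyl-4-oxonon-5-en-1-ylidene]propanedioate | COC(=O)C(C(=O)OC)=CCCC(=O)/C=C(\C)CCCCl | intermediate
11 | chlorotriethylsilane | CC[Si](CC)(CC)Cl | starting material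
12 | methyl 2-[(1S,2R)-2-(3-chloropropyl)-2-methyl-4-[(triethylsilyl)oxy]cyclohex-3-en-1-yl]-3-methoxy-3-[(triethylsilyl)oxy]prop-2-enoate | COC(=O)C(=C(OC)O[Si](CC)(CC)CC)[C@H]1CCC(O[Si](CC)(CC)CC)=C[C@]1(C)CCCCl | intermediate
13 | dimethyl 2-[(1R,2R)-2-(3-chloropropyl)-2-methyl-4-(triethylsilyloxy)cyclohex-3-en-1-yl]propanedioate | COC(=O)C(C(=O)OC)[C@H]1CCC(O[Si](CC)(CC)CC)=C[C@]1(C)CCCCl | intermediate
14 | dimethyl (4aR,8aS)-4a-methyl-6-[(triethylsilyl)oxy]-3,4,4a,7,8,8a-hexahydronaphthalene-1,1(2H)-dicarboxylate | CC[Si](CC)(CC)OC1=C[C@]2(C)CCCC(C(=O)OC)(C(=O)OC)[C@H]2CC1 | intermediate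
15 | (2E)-3-methylpent-2-en-4-yn-1-ol | C#C/C(C)=C/CO | starting material
16 | (2E)-3-methylpenta-2,4-dien-1-ol | C=C/C(C)=C/CO | intermediate
17 | (3E)-5-bromo-3-methylpenta-1,3-diene | C=C/C(C)=C/CBr | intermediate
18 | dimethyl (4aR,5R,8aS)-4a-methyl-5-[(2E)-3-methylpenta-2,4-dien-1-yl]-6-oxooctahydronaphthalene-1,1(2H)-dicarboxylate | C=C/C(C)=C/C[C@H]1C(=O)CC[C@@H]2C(C(=O)OC)(C(=O)OC)CCC[C@@]12C | intermediate
19 | dimethyl (4aR,5S,8aS)-4a-methyl-5-[(2E)-3-methylpenta-2,4-dien-1-yl]-6-oxooctahydronaphthalene-1,1(2H)-dicarboxylate | C=C/C(C)=C/C[C@@H]1C(=O)CC[C@@H]2C(C(=O)OC)(C(=O)OC)CCC[C@@]12C | intermediate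
20 | dimethyl (4aS,5R,8aS)-4a-methyl-6-methylidene-5-[(2E)-3-methylpenta-2,4-dien-1-yl]octahydronaphthalene-1,1(2H)-dicarboxylate | C=C/C(C)=C/C[C@@H]1C(=C)CC[C@@H]2C(C(=O)OC)(C(=O)OC)CCC[C@@]12C | intermediate
21 | [(4aS,5R,8aS)-4a-methyl-6-methylidene-5-[(2E)-3-methylpenta-2,4-dien-1-yl]octahydronaphthalene-1,1(2H)-diyl]dimethanol | C=C/C(C)=C/C[C@@H]1C(=C)CC[C@@H]2C(CO)(CO)CCC[C@@]12C | intermediate
22 | [(4aS,5R,8aS)-4a-methyl-6-methylidene-5-[(2E)-3-methylpenta-2,4-dien-1-yl]octahydronaphthalene-1,1(2H)-diyl]bis(methylene) diacetate | C=C/C(C)=C/C[C@@H]1C(=C)CC[C@@H]2C(COC(C)=O)(COC(C)=O)CCC[C@@]12C | target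

**Step count and risks**

Total step count: 14.
Longest linear sequence: 11 steps (step 1 or 2, then steps 3, 4, 5, 6, 7, 10, 11, 12, 13, 14).

Steps most likely to fail:

1. Step 6. The scandium–pybox complex may discriminate the two faces of the chelated C4=C5 unit poorly, chloride released from Et3SiCl may displace triflate at scandium and slow turnover, and unbound substrate may then cyclise without facial control. The fallback sets out from 10 and comes back at 19. The chiral Lewis acid is given up and ring B is closed by the established racemic cathodic electrohydrocyclisation of tethered activated alkenes (undivided cell, graphite cathode, sacrificial Mg anode, n-Bu4NBF4, DMF, excess Et3SiCl). This should give 12 together with its mirror image, the (1R,2S)-bis-silyl ketene acetal F1, and after work-up 13 together with the (1S,2S)-malonate F2. The racemate is carried through steps 7, 10 and 11 as written, which gives beside 14, 18 and 19 the (4aS,8aR)-silyl enol ether F3, the (4aS,5S,8aR)-ketone F4 and the (4aS,5R,8aR)-ketone F5. Preparative chromatography on a chiral stationary phase (amylose tris(3,5-dimethylphenylcarbamate), hexane/2-propanol) then removes F5 and returns the route to 19.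

2. Step 10. C-alkylation of the hindered ammonium enolate, next to the quaternary C10, by the labile dienyl bromide may be slow, so that proton transfer, O-alkylation or loss of the E geometry of the bromide take over. The fallback sets out from 14 and comes back at 20, building the chain in stages. Tsuji allylation of the silyl enol ether with allyl methyl carbonate (Pd2(dba)3, dppe, zerovalent palladium, THF, reflux) should give the C9-allyl ketone, expected mainly as the axial (4aR,5R,8aS)-allyl ketone F6. NaOMe in MeOH would equilibrate it to the equatorial (4aR,5S,8aS)-allyl ketone F7. Cross-metathesis of F7 with methacrolein (second-generation Hoveyda–Grubbs catalyst, RuCl2(H2IMes)(=CH-C6H4-2-OiPr), CH2Cl2, 40 °C) should give the (2E)-enal F8. Wittig methylenation of both the aldehyde and the C8 ketone with excess Ph3PCH3Br/KOtBu would then deliver 20.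

3. Step 11. The equilibrium at C9 may not favour the equatorial chain strongly enough, leaving a mixture of epimers that is hard to separate. The fallback sets out from 18 (or the mixture of 18 and 19) and comes back at 19, setting C9 under kinetic control instead. Equilibrating enol silylation (Me3SiOTf, Et3N, CH2Cl2, 0 °C to rt) should give the tetrasubstituted C8–C9 trimethylsilyl enol ether F9. Its protodesilylation at low temperature (n-Bu4NF, AcOH, THF, −78 °C) should deliver the proton to C9 axially from the face opposite the C10 methyl group and so give 19. Any enol ether formed towards C7 returns 18 and is recycled.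

Further compounds
F1 | step 6 | methyl 2-[(1R,2S)-2-(3-chloropropyl)-2-methyl-4-[(triethylsilyl)oxy]cyclohex-3-en-1-yl]-3-methoxy-3-[(triethylsilyl)oxy]prop-2-enoate | COC(=O)C(=C(OC)O[Si](CC)(CC)CC)[C@@H]1CCC(O[Si](CC)(CC)CC)=C[C@@]1(C)CCCCl
F2 | step 6 | dimethyl 2-[(1S,2S)-2-(3-chloropropyl)-2-methyl-4-(triethylsilyloxy)cyclohex-3-en-1-yl]propanedioate | COC(=O)C(C(=O)OC)[C@@H]1CCC(O[Si](CC)(CC)CC)=C[C@@]1(C)CCCCl
F3 | step 6 | dimethyl (4aS,8aR)-4a-methyl-6-[(triethylsilyl)oxy]-3,4,4a,7,8,8a-hexahydronaphthalene-1,1(2H)-dicarboxylate | CC[Si](CC)(CC)OC1=C[C@@]2(C)CCCC(C(=O)OC)(C(=O)OC)[C@@H]2CC1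
F4 | step 6 | dimethyl (4aS,5S,8aR)-4a-methyl-5-[(2E)-3-methylpenta-2,4-dien-1-yl]-6-oxooctahydronaphthalene-1,1(2H)-dicarboxylate | C=C/C(C)=C/C[C@@H]1C(=O)CC[C@H]2C(C(=O)OC)(C(=O)OC)CCC[C@]12C
F5 | step 6 | dimethyl (4aS,5R,8aR)-4a-methyl-5-[(2E)-3-methylpenta-2,4-dien-1-yl]-6-oxooctahydronaphthalene-1,1(2H)-dicarboxylate | C=C/C(C)=C/C[C@H]1C(=O)CC[C@H]2C(C(=O)OC)(C(=O)OC)CCC[C@]12C
F6 | step 10 | dimethyl (4aR,5R,8aS)-4a-methyl-6-oxo-5-(prop-2-en-1-yl)octahydronaphthalene-1,1(2H)-dicarboxylate | C=CC[C@H]1C(=O)CC[C@@H]2C(C(=O)OC)(C(=O)OC)CCC[C@@]12C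
F7 | step 10 | dimethyl (4aR,5S,8aS)-4a-methyl-6-oxo-5-(prop-2-en-1-yl)octahydronaphthalene-1,1(2H)-dicarboxylate | C=CC[C@@H]1C(=O)CC[C@@H]2C(C(=O)OC)(C(=O)OC)CCC[C@@]12C
F8 | step 10 | dimethyl (4aR,5S,8aS)-4a-methyl-5-[(2E)-3-methyl-4-oxobut-2-en-1-yl]-6-oxooctahydronaphthalene-1,1(2H)-dicarboxylate | O=C/C(C)=C/C[C@@H]1C(=O)CC[C@@H]2C(C(=O)OC)(C(=O)OC)CCC[C@@]12C
F9 | step 11 | dimethyl (4aR,8aS)-4a-methyl-5-[(2E)-3-methylpenta-2,4-dien-1-yl]-6-[(trimethylsilyl)oxy]-3,4,4a,7,8,8a-hexahydronaphthalene-1,1(2H)-dicarboxylate | C=C/C(C)=C/CC1=C(O[Si](C)(C)C)CC[C@@H]2C(C(=O)OC)(C(=O)OC)CCC[C@@]12C
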